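**Plan**
- Retrosynthesis: the C2 aryl acetate is cut at C(aryl)–O back to an aryl methyl ketone (Baeyer–Villiger). The benzene ring is then cut at C1–C6 and C2–C3 into chiral ynone 8 and 1,1-dimethoxy-3-silyloxybutadiene 11. The ynone is cut at its acyl–alkyne and alkyne–CH2 bonds into acetyl chloride, acetylide and (R)-1,2-epoxytridecane.
- Enabling feature: on the benzene ring the C3 methoxy and the free C5 hydroxyl are meta to each other, which matches the ketene-acetal carbon and the silyl-enol-ether carbon of the diene. The C2 acetoxy group is an oxidised acetyl group, and acetyl is what activates an alkyne as dienophile.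
- Forward: the chain is joined first (epoxide, alkynol, acetate, ynone; steps 1–5) and the diene is made in two steps (6–7). The only ring, the benzene ring, arises in step 8 by cycloaddition and loss of methanol. Step 9 turns acetyl into acetoxy.
- Stereochemistry: the single stereocentre (R, C2 of the tridecyl chain) comes from the hydrolytic kinetic resolution of racemic 1,2-epoxytridecane in step 2. No later step breaks a bond to it.

Key step: step 8

Remark: the stereocentre of the target is read as (R). The (R,R) enantiomer of (salen)Co(OAc) [salen = dianion of N,N'-bis(3,5-di-tert-butylsalicylidene)cyclohexane-1,2-diamine] is taken to be the one that leaves the (R)-enantiomer of a simple 1-alkene oxide unreacted.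

**Route**

Step 1
Reactants: 1 1-tridecene
Product: 2 rac-1,2-epoxytridecane (2-undecyloxirane)
Conditions: mCPBA (1.2 equiv), CH2Cl2, 0 °C to rt
Reagents that add atoms: mCPBA, OOC(=O)c1cccc(Cl)c1
Why: Prilezhaev epoxidation of an unhindered terminal alkene by a peracid is reliable, and the racemate is what the next step needs.

Step 2
Reactants: 2 rac-1,2-epoxytridecane
Product: 3 (R)-1,2-epoxytridecane
Conditions: (R,R)-(salen)Co(OAc) (0.5 mol%), H2O (0.55 equiv), minimum THF, 0 °C to rt; epoxide separated from the diol by distillation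
Reagents that add atoms: none
Why: In this hydrolytic kinetic resolution the chiral trivalent-cobalt salen catalyst should hydrolyse the (S)-epoxide much faster than the (R)-epoxide, so the unreacted (R)-epoxide is recovered and the stereocentre of the target is set by catalyst control.

Step 3
Reactants: 3 (R)-1,2-epoxytridecane; 4 lithium acetylide–ethylenediamine complex
Product: 5 (R)-pentadec-1-yn-4-ol
Conditions: LiC≡CH·H2NCH2CH2NH2 (1.5 equiv), DMSO, 0 °C to rt; then H2O
Reagents that add atoms: none
Why: SN2 opening of a terminal epoxide by an acetylide takes place at the unsubstituted CH2 carbon, so the C–O bond at the stereocentre is not broken and the (R) configuration is kept.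

Step 4
Reactants: 5 (R)-pentadec-1-yn-4-ol
Product: 6 (R)-pentadec-1-yn-4-yl acetate
Conditions: Ac2O, pyridine, DMAP (cat.), CH2Cl2, 0 °C to rt
Reagents that add atoms: acetic anhydride, CC(=O)OC(C)=O
Why: DMAP-catalysed acylation of a secondary alcohol installs the side-chain acetate of the target early and removes the free hydroxyl that could later add to the ynone.

Step 5
Reactants: 6 (R)-pentadec-1-yn-4-yl acetate; 7 acetyl chloride
Product: 8 (R)-2-oxoheptadec-3-yn-6-yl acetate
Conditions: PdCl2(PPh3)2 (2 mol%), CuI (4 mol%), Et3N (1.05 equiv), THF, rt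
Reagents that add atoms: none
Why: In this acyl Sonogashira coupling acetyl chloride adds oxidatively to zerovalent palladium, the copper acetylide transmetalates and reductive elimination gives the ynone; a single equivalent of amine keeps the medium close to neutral so that the acetate and the acidic CH2 next to the alkyne are left alone.

Step 6
Reactants: 7 acetyl chloride; 9 1,1-dimethoxyethene
Product: 10 4,4-dimethoxybut-3-en-2-one
Conditions: 9 (2.2 equiv), Et2O, 0 °C to rt
Reagents that add atoms: none
Why: C-acylation of the nucleophilic ketene acetal by the acid chloride and loss of HCl from the dialkoxycarbenium ion give the beta,beta-dimethoxy enone; the second equivalent of 9 traps HCl as methyl acetate and chloromethane, so no amine that would turn acetyl chloride into ketene is present.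

Step 7
Reactants: 10 4,4-dimethoxybut-3-en-2-one
Product: 11 1,1-dimethoxy-3-(trimethylsilyloxy)buta-1,3-diene
Conditions: TMSOTf (1.1 equiv), Et3N (1.3 equiv), Et2O, 0 °C to rt; filtered and distilled under exclusion of moisture
Reagents that add atoms: trimethylsilyl trifluoromethanesulfonate, C[Si](C)(C)OS(=O)(=O)C(F)(F)F
Why: In this soft enolisation O-silylation of the vinylogous ester carbonyl gives a dialkoxy-stabilised allyl cation that the amine deprotonates at the only available position, the methyl group, which gives the cross-conjugated silyl enol ether (silyl dienol ether formation).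

Step 8
Reactants: 8 (R)-2-oxoheptadec-3-yn-6-yl acetate; 11 1,1-dimethoxy-3-(trimethylsilyloxy)buta-1,3-diene
Product: 14 (R)-1-(2-acetyl-5-hydroxy-3-methoxyphenyl)tridecan-2-yl acetate, via ketal cycloadduct 12 (not isolated), via aryl trimethylsilyl ether 13 (not isolated)
Conditions: 11 (2.5 equiv), toluene, 110 °C, sealed tube; then 0.1 M HCl, THF, rt
Reagents that add atoms: none
Why: The electron-rich diene 11 and the electron-poor ynone 8 should combine in a normal-electron-demand, concerted but strongly asynchronous [4+2] cycloaddition (Diels–Alder reaction) that forms the bonds that become C1–C6 and C2–C3 of the arene and gives the cyclohexa-1,4-diene ketal 12. The closest known reaction type is the Diels–Alder reaction and aromatisation of 1,1-dialkoxy-3-silyloxybutadienes with beta-alkyl-substituted acetylenic esters and ketones, which gives 2-acyl-3-alkoxy-5-hydroxyarenes. The six-membered ring closes by intermolecular [4+2] cycloaddition, both ring bonds forming in one step; 1,4-elimination of methanol from the ketal carbon and the ring CH2 of 12 then makes the ring aromatic (13), and dilute acid cleaves the aryl silyl ether to the C5 phenol. No stereocentre is formed, and the side-chain stereocentre, two atoms away from the alkyne, takes no part. The step needs regioselectivity: the CH2 terminus of the diene is its most nucleophilic carbon because all three oxygen donors push electron density there, and it bonds to the beta-carbon of the ynone, its most electrophilic carbon, so the ketene-acetal carbon ends up next to the acetyl group and the C3 methoxy and C5 hydroxyl come out already differentiated.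

Step 9
Reactants: 14 (R)-1-(2-acetyl-5-hydroxy-3-methoxyphenyl)tridecan-2-yl acetate
Product: 15 (R)-1-(2-acetoxy-5-hydroxy-3-methoxyphenyl)tridecan-2-yl acetate
Conditions: mCPBA (1.3 equiv), CH2Cl2, 0 °C to rt
Reagents that add atoms: mCPBA, OOC(=O)c1cccc(Cl)c1
Why: In this Baeyer–Villiger oxidation the peracid adds to the acetyl carbonyl, which the two ortho substituents twist out of conjugation, and in the Criegee intermediate the aryl group, made electron-rich by the para hydroxyl and the ortho methoxy group, should migrate in preference to methyl to give the aryl acetate, as peracid oxidation of para-hydroxyacetophenones to hydroquinone monoacetates does, while the alkyl acetate and the stereocentre are untouched.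

**Compound list**
1 | 1-tridecene | CCCCCCCCCCCC=C | starting material
2 | rac-1,2-epoxytridecane (2-undecyloxirane) | CCCCCCCCCCCC1CO1 | intermediate
3 | (R)-1,2-epoxytridecane | CCCCCCCCCCC[C@@H]1CO1 | intermediate
4 | lithium acetylide–ethylenediamine complex | [Li+].[C-]#C.NCCN | starting material
5 | (R)-pentadec-1-yn-4-ol | CCCCCCCCCCC[C@H](CC#C)O | intermediate
6 | (R)-pentadec-1-yn-4-yl acetate | CCCCCCCCCCC[C@H](CC#C)OC(C)=O | intermediate
7 | acetyl chloride | CC(=O)Cl | starting material
8 | (R)-2-oxoheptadec-3-yn-6-yl acetate | CCCCCCCCCCC[C@H](CC#CC(C)=O)OC(C)=O | intermediate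
9 | 1,1-dimethoxyethene | C=C(OC)OC | starting material
10 | 4,4-dimethoxybut-3-en-2-one | CC(=O)C=C(OC)OC | intermediate
11 | 1,1-dimethoxy-3-(trimethylsilyloxy)buta-1,3-diene | COC(OC)=CC(=C)O[Si](C)(C)C | intermediate
12 | (R)-1-[2-acetyl-3,3-dimethoxy-5-(trimethylsilyloxy)cyclohexa-1,4-dien-1-yl]tridecan-2-yl acetate | CCCCCCCCCCC[C@H](CC1=C(C(C)=O)C(OC)(OC)C=C(O[Si](C)(C)C)C1)OC(C)=O | intermediate (not isolated)
13 | (R)-1-[2-acetyl-3-methoxy-5-(trimethylsilyloxy)phenyl]tridecan-2-yl acetate | CCCCCCCCCCC[C@H](Cc1cc(O[Si](C)(C)C)cc(OC)c1C(C)=O)OC(C)=O | intermediate (not isolated)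
14 | (R)-1-(2-acetyl-5-hydroxy-3-methoxyphenyl)tridecan-2-yl acetate | CCCCCCCCCCC[C@H](Cc1cc(O)cc(OC)c1C(C)=O)OC(C)=O | intermediate
15 | (R)-1-(2-acetoxy-5-hydroxy-3-methoxyphenyl)tridecan-2-yl acetate | CCCCCCCCCCC[C@H](Cc1cc(O)cc(OC)c1OC(C)=O)OC(C)=O | target

**Step count**
Total steps: 9. Longest linear sequence: 7 (steps 1, 2, 3, 4, 5, 8, 9). The diene branch (steps 6, 7) joins at step 8.

**Steps most likely to fail**

Step 8. The beta-alkyl-substituted ynone may add so slowly that thermal breakdown or self-condensation of the ketene-acetal diene, or a one-bond Michael-type addition that does not close to the ring, outruns the cycloaddition. The fallback builds the target on a preformed arene without a cycloaddition. It sets out from epoxide 3 and comes back to the route at 15.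
- Commercial 5-bromovanillin F1 would be benzylated (BnBr, K2CO3, DMF) to 4-(benzyloxy)-3-bromo-5-methoxybenzaldehyde F2.
- mCPBA in CH2Cl2 (Dakin-type Baeyer–Villiger oxidation of the electron-rich aldehyde) would give 4-(benzyloxy)-3-bromo-5-methoxyphenyl formate F3, which K2CO3 in MeOH would cleave to 4-(benzyloxy)-3-bromo-5-methoxyphenol F4.
- Silylation (i-Pr3SiCl, imidazole, DMF) would give [4-(benzyloxy)-3-bromo-5-methoxyphenoxy]triisopropylsilane F5.
- Bromine–lithium exchange (n-BuLi, THF, −78 °C) would give [2-(benzyloxy)-3-methoxy-5-(triisopropylsilyloxy)phenyl]lithium F6. In the presence of BF3·OEt2 this should open 3 at its CH2 carbon to (R)-1-[2-(benzyloxy)-3-methoxy-5-(triisopropylsilyloxy)phenyl]tridecan-2-ol F7.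
- Hydrogenolysis (H2, Pd/C, EtOAc) would give (R)-1-[2-hydroxy-3-methoxy-5-(triisopropylsilyloxy)phenyl]tridecan-2-ol F8.
- Ac2O, pyridine and DMAP would acetylate both hydroxyls to (R)-1-[2-acetoxy-3-methoxy-5-(triisopropylsilyloxy)phenyl]tridecan-2-yl acetate F9.
- Bu4NF buffered with AcOH (THF, 0 °C) would free the C5 phenol and give 15.

Step 9. The peracid may oxidise the free, electron-rich phenol ring (ring hydroxylation leading on to quinones) in competition with addition to the hindered carbonyl and aryl migration. The fallback masks the phenol for the oxidation. It sets out from 14 and comes back at 15.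
- TBSCl and imidazole in DMF would give (R)-1-[2-acetyl-5-(tert-butyldimethylsilyloxy)-3-methoxyphenyl]tridecan-2-yl acetate F10.
- mCPBA with NaHCO3 in CH2Cl2 would give (R)-1-[2-acetoxy-5-(tert-butyldimethylsilyloxy)-3-methoxyphenyl]tridecan-2-yl acetate F11.
- Bu4NF buffered with AcOH (THF, 0 °C) would remove the silyl group without touching the aryl acetate and give 15.

Step 5. The amine may turn acetyl chloride into ketene, and it may isomerise the product ynone at its acidic CH2 or eliminate acetic acid from it, so the coupling could stall or the ynone be lost. The fallback makes the ynone by oxidation of a propargylic alcohol under non-basic conditions. It sets out from epoxide 3 and comes back at 8.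
- Commercial racemic but-3-yn-2-ol F12 would be silylated (TBSCl, imidazole, CH2Cl2) to tert-butyl(but-3-yn-2-yloxy)dimethylsilane F13.
- n-BuLi (THF, −78 °C) would give its lithium acetylide F14. With BF3·OEt2 this should open 3 at the CH2 carbon to (6R)-2-(tert-butyldimethylsilyloxy)heptadec-3-yn-6-ol F15, as a mixture of C2 epimers that does not matter.
- Ac2O, pyridine and DMAP would give (6R)-2-(tert-butyldimethylsilyloxy)heptadec-3-yn-6-yl acetate F16.
- HF·pyridine in THF would give (6R)-2-hydroxyheptadec-3-yn-6-yl acetate F17.
- Dess–Martin periodinane with NaHCO3 in CH2Cl2 would oxidise the propargylic alcohol to ynone 8.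

**Further compounds**
F1 | step 8 | 5-bromovanillin (3-bromo-4-hydroxy-5-methoxybenzaldehyde) | O=Cc1cc(Br)c(O)c(OC)c1
F2 | step 8 | 4-(benzyloxy)-3-bromo-5-methoxybenzaldehyde | O=Cc1cc(Br)c(OCc2ccccc2)c(OC)c1
F3 | step 8 | 4-(benzyloxy)-3-bromo-5-methoxyphenyl formate | O=COc1cc(Br)c(OCc2ccccc2)c(OC)c1
F4 | step 8 | 4-(benzyloxy)-3-bromo-5-methoxyphenol | Oc1cc(Br)c(OCc2ccccc2)c(OC)c1
F5 | step 8 | [4-(benzyloxy)-3-bromo-5-methoxyphenoxy]triisopropylsilane | CC(C)[Si](Oc1cc(Br)c(OCc2ccccc2)c(OC)c1)(C(C)C)C(C)C
F6 | step 8 | [2-(benzyloxy)-3-methoxy-5-(triisopropylsilyloxy)phenyl]lithium | [Li]c1cc(O[Si](C(C)C)(C(C)C)C(C)C)cc(OC)c1OCc1ccccc1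
F7 | step 8 | (R)-1-[2-(benzyloxy)-3-methoxy-5-(triisopropylsilyloxy)phenyl]tridecan-2-ol | CCCCCCCCCCC[C@H](Cc1cc(O[Si](C(C)C)(C(C)C)C(C)C)cc(OC)c1OCc1ccccc1)O
F8 | step 8 | (R)-1-[2-hydroxy-3-methoxy-5-(triisopropylsilyloxy)phenyl]tridecan-2-ol | CCCCCCCCCCC[C@H](Cc1cc(O[Si](C(C)C)(C(C)C)C(C)C)cc(OC)c1O)O
F9 | step 8 | (R)-1-[2-acetoxy-3-methoxy-5-(triisopropylsilyloxy)phenyl]tridecan-2-yl acetate | CCCCCCCCCCC[C@H](Cc1cc(O[Si](C(C)C)(C(C)C)C(C)C)cc(OC)c1OC(C)=O)OC(C)=O
F10 | step 9 | (R)-1-[2-acetyl-5-(tert-butyldimethylsilyloxy)-3-methoxyphenyl]tridecan-2-yl acetate | CCCCCCCCCCC[C@H](Cc1cc(O[Si](C)(C)C(C)(C)C)cc(OC)c1C(C)=O)OC(C)=O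
F11 | step 9 | (R)-1-[2-acetoxy-5-(tert-butyldimethylsilyloxy)-3-methoxyphenyl]tridecan-2-yl acetate | CCCCCCCCCCC[C@H](Cc1cc(O[Si](C)(C)C(C)(C)C)cc(OC)c1OC(C)=O)OC(C)=O
F12 | step 5 | but-3-yn-2-ol (racemic) | CC(O)C#C
F13 | step 5 | tert-butyl(but-3-yn-2-yloxy)dimethylsilane | CC(C#C)O[Si](C)(C)C(C)(C)C
F14 | step 5 | lithium acetylide of tert-butyl(but-3-yn-2-yloxy)dimethylsilane | [Li]C#CC(C)O[Si](C)(C)C(C)(C)C
F15 | step 5 | (6R)-2-(tert-butyldimethylsilyloxy)heptadec-3-yn-6-ol | CCCCCCCCCCC[C@H](CC#CC(C)O[Si](C)(C)C(C)(C)C)O
F16 | step 5 | (6R)-2-(tert-butyldimethylsilyloxy)heptadec-3-yn-6-yl acetate | CCCCCCCCCCC[C@H](CC#CC(C)O[Si](C)(C)C(C)(C)C)OC(C)=O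
F17 | step 5 | (6R)-2-hydroxyheptadec-3-yn-6-yl acetate | CCCCCCCCCCC[C@H](CC#CC(C)O)OC(C)=O
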